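**Plan**

1. Ring numbering used here: O1, C2 (Me), C3 (CH2OH), C4 (CH2CO2R), C5 (CO2Me), C6 (=CH–O). Cuts: the two O–benzyl bonds; the C3 carbinol back to an N-acyl thiazolidinethione; then, in one event, O1–C6 and C2–C3, which opens the ring to acetaldehyde plus an open chain.
2. Enabling feature: O1 is both the β-oxygen of a C2–C3 aldol and the heteroatom of the vinylogous carbonate O1–C6=C5–CO2Me, so a C=O unit can be inserted between a C3 enolate and a C6 that carries a leaving group (OMe).
3. Further cuts: imide N–C and arylethyl ester O–C back to a prochiral glutaric anhydride (temporary ring); C6 back to methyl formate; the C4 core back to C3-symmetric trimethyl methanetriacetate (dimethyl glutaconate + dimethyl malonate).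
4. Forward: chain first (steps 1–3), the two remaining arms differentiated through the anhydride (steps 4–7), the dihydropyran closes in step 8, then the acyl group is reduced and the phenols are freed.
5. Stereochemistry: C4 from catalytic enantioselective anhydride alcoholysis; C2 and C3 from the syn-aldol directed by (4S)-4-benzyl-1,3-thiazolidine-2-thione (syn aldol = 2,3-trans ring). No later intermediate has an enolisable carbonyl at C3, so these centres are not expected to scramble.

Key step: step 8

Remark: the sense of the alkaloid-catalysed anhydride opening in step 6 is assigned by analogy with 3-alkylglutaric anhydrides; should a first run show the opposite sense, the pseudo-enantiomeric (DHQD)2AQN is used instead, with nothing else changed.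

**Route**

Step 1
Reactants: 1 dimethyl (E)-pent-2-enedioate (dimethyl glutaconate); 2 dimethyl malonate
Product: 3 dimethyl 3-[bis(methoxycarbonyl)methyl]pentanedioate
Conditions: NaOMe (0.2 equiv), MeOH, 65 °C
Reagents that add atoms: none
Why: Base-catalysed Michael addition of the malonate anion to the β-carbon of the glutaconate; the new CH carries two identical arms and is not a stereocentre.

Step 2
Reactants: 3 dimethyl 3-[bis(methoxycarbonyl)methyl]pentanedioate
Product: 4 trimethyl methanetriacetate [dimethyl 3-(2-methoxy-2-oxoethyl)pentanedioate]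
Conditions: NaCl (1.5 equiv), H2O (2 equiv), DMSO, 150 °C
Reagents that add atoms: none
Why: Krapcho dealkoxycarbonylation removes one ester from the geminal diester only and should leave the C3-symmetric triester.

Step 3
Reactants: 4 trimethyl methanetriacetate
Product: 6 dimethyl 3-[(1E)-1,3-dimethoxy-3-oxoprop-1-en-2-yl]pentanedioate, via sodium formyl-ester enolate 5 (not isolated)
Conditions: NaH (1.05 equiv), HCO2Me (5 equiv), THF, 0 → 23 °C; then DMF, Me2SO4 (1.1 equiv), 23 °C
Reagents that add atoms: methyl formate (COC=O); dimethyl sulfate (COS(=O)(=O)OC)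
Why: Crossed Claisen formylation followed by O-methylation of the enolate is the standard entry to β-methoxyacrylates; the three arms of 4 are equivalent, so any arm gives the same achiral product, and one equivalent of base limits the reaction to one arm on average (E enol ether expected, geometry immaterial because C6 ends in the ring).

Step 4
Reactants: 6 dimethyl 3-[(1E)-1,3-dimethoxy-3-oxoprop-1-en-2-yl]pentanedioate
Product: 7 3-[(1E)-1,3-dimethoxy-3-oxoprop-1-en-2-yl]pentanedioic acid
Conditions: LiOH (2.2 equiv), THF/H2O 3:1, 0 °C; then 1 M HCl to pH 2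
Reagents that add atoms: lithium hydroxide ([Li+].[OH-])
Why: Saponification, in which the two unhindered saturated methyl esters should hydrolyse far faster than the α-branched push–pull (vinylogous carbonate) acrylate ester.

Step 5
Reactants: 7 3-[(1E)-1,3-dimethoxy-3-oxoprop-1-en-2-yl]pentanedioic acid
Product: 8 methyl (2E)-2-(2,6-dioxooxan-4-yl)-3-methoxyprop-2-enoate
Conditions: Ac2O, 80 °C; evaporation with toluene
Reagents that add atoms: none
Why: Cyclodehydration of the 1,5-diacid with acetic anhydride gives the six-membered cyclic anhydride, a temporary ring that turns the two arms into enantiotopic acyl donors.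

Step 6
Reactants: 8 methyl (2E)-2-(2,6-dioxooxan-4-yl)-3-methoxyprop-2-enoate; 9 2-[3,4-bis(benzyloxy)phenyl]ethanol
Product: 10 (3R)-5-{2-[3,4-bis(benzyloxy)phenyl]ethoxy}-3-[(1E)-1,3-dimethoxy-3-oxoprop-1-en-2-yl]-5-oxopentanoic acid
Conditions: 9 (1.2 equiv), (DHQ)2AQN (hydroquinine anthraquinone-1,4-diyl diether, 0.2 equiv), toluene/MTBE 1:1, −30 °C
Reagents that add atoms: none
Why: Cinchona-alkaloid-catalysed enantioselective alcoholysis (desymmetrisation) of a 3-substituted glutaric anhydride, in which the quinuclidine nitrogen activates alcohol 9 for attack on one enantiotopic carbonyl; this sets C4 and installs the arylethyl ester directly.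

Step 7
Reactants: 10 (3R)-5-{2-[3,4-bis(benzyloxy)phenyl]ethoxy}-3-[(1E)-1,3-dimethoxy-3-oxoprop-1-en-2-yl]-5-oxopentanoic acid; 11 (4S)-4-benzyl-1,3-thiazolidine-2-thione
Product: 12 2-[3,4-bis(benzyloxy)phenyl]ethyl (3R)-5-[(4S)-4-benzyl-2-sulfanylidene-1,3-thiazolidin-3-yl]-3-[(1E)-1,3-dimethoxy-3-oxoprop-1-en-2-yl]-5-oxopentanoate
Conditions: EDC·HCl (1.3 equiv), DMAP (0.2 equiv), CH2Cl2, 0 → 23 °C
Reagents that add atoms: none
Why: Carbodiimide/DMAP N-acylation of the thiazolidinethione turns the free acid arm into a chelating, readily enolised and later reducible acyl group that also carries the stereodirecting element.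

Step 8
Reactants: 12 2-[3,4-bis(benzyloxy)phenyl]ethyl (3R)-5-[(4S)-4-benzyl-2-sulfanylidene-1,3-thiazolidin-3-yl]-3-[(1E)-1,3-dimethoxy-3-oxoprop-1-en-2-yl]-5-oxopentanoate; 13 acetaldehyde
Product: 15 methyl (2R,3S,4S)-3-{[(4S)-4-benzyl-2-sulfanylidene-1,3-thiazolidin-3-yl]carbonyl}-4-(2-{2-[3,4-bis(benzyloxy)phenyl]ethoxy}-2-oxoethyl)-2-methyl-3,4-dihydro-2H-pyran-5-carboxylate, via trichlorotitanium syn-aldolate 14 (not isolated)
Conditions: TiCl4 (1.05 equiv), iPr2NEt (1.1 equiv), NMP (1.0 equiv), CH2Cl2, 0 °C; 13 (3 equiv), −78 °C; then TiCl4 (1.0 equiv), −78 → −20 °C; NH4Cl (aq)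
Reagents that add atoms: none
Why: TiCl4/iPr2NEt/NMP should enolise only the chelating N-acylthiazolidinethione arm to its Z-chlorotitanium enolate, which adds to acetaldehyde through a closed chair (Zimmerman–Traxler) transition state to form C2–C3; the resulting titanium alkoxide, six atoms from C6, then adds to the β-methoxyacrylate once its carbonyl is activated by the second equivalent of TiCl4, and methoxide is expelled (oxa-Michael addition/β-elimination), which forms O1–C6 and restores the C5=C6 enol ether. The closest known reaction types are the auxiliary-controlled titanium syn-aldol of N-acylthiazolidinethiones with aliphatic aldehydes and the acid-promoted alkoxy exchange (vinylogous transesterification) of β-alkoxyacrylates. The dihydropyran closes in the 6-endo-trig mode at C6, followed by loss of methanol. C3 is set by the auxiliary, whose benzyl group shields one enolate face in the non-chelated (Evans-syn) transition state, and C2 by the Z-enolate geometry in the chair, which enforces the syn aldol that corresponds to the 2,3-trans ring; with the (4S)-auxiliary this syn pair is the (2S,3R) one that places the C3 acyl group trans to the C4 side chain, the C4 centre being a spectator. The step needs chemoselective enolisation (secured by bidentate binding of TiCl4 to the thioimide and its higher acidity than the ester arm), acetaldehyde acting only as the electrophile (no free base, −78 °C), and O-attack at C6 in place of lactonisation onto the saturated ester (secured by preferential Lewis-acid activation of the more basic vinylogous-carbonate carbonyl).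

Step 9
Reactants: 15 methyl (2R,3S,4S)-3-{[(4S)-4-benzyl-2-sulfanylidene-1,3-thiazolidin-3-yl]carbonyl}-4-(2-{2-[3,4-bis(benzyloxy)phenyl]ethoxy}-2-oxoethyl)-2-methyl-3,4-dihydro-2H-pyran-5-carboxylate
Product: 16 methyl (2R,3R,4S)-4-(2-{2-[3,4-bis(benzyloxy)phenyl]ethoxy}-2-oxoethyl)-3-(hydroxymethyl)-2-methyl-3,4-dihydro-2H-pyran-5-carboxylate
Conditions: NaBH4 (2.5 equiv), THF/EtOH 10:1, −10 → 0 °C; NH4Cl (aq)
Reagents that add atoms: none
Why: Hydride reduction of the activated N-acylthiazolidinethione (through the aldehyde, which is reduced at once) should give the primary alcohol and release the auxiliary, while both esters and the vinylogous carbonate are inert to NaBH4 at this temperature and no stereocentre is touched.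

Step 10
Reactants: 16 methyl (2R,3R,4S)-4-(2-{2-[3,4-bis(benzyloxy)phenyl]ethoxy}-2-oxoethyl)-3-(hydroxymethyl)-2-methyl-3,4-dihydro-2H-pyran-5-carboxylate
Product: 17 methyl (2R,3R,4S)-4-{2-[2-(3,4-dihydroxyphenyl)ethoxy]-2-oxoethyl}-3-(hydroxymethyl)-2-methyl-3,4-dihydro-2H-pyran-5-carboxylate (CNP0204147.1)
Conditions: H2 (1 atm), Pd/C (10% w/w), EtOAc, 23 °C
Reagents that add atoms: none
Why: Hydrogenolysis of the two aryl benzyl ethers over Pd/C under neutral conditions, in which the push–pull enol-ether double bond should not be hydrogenated and the δ-hydroxy ester sees neither acid nor base.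

**Compound list**

1 | dimethyl (E)-pent-2-enedioate (dimethyl glutaconate) | COC(=O)/C=C/CC(=O)OC | starting material
2 | dimethyl malonate | COC(=O)CC(=O)OC | starting material
3 | dimethyl 3-[bis(methoxycarbonyl)methyl]pentanedioate | COC(=O)CC(CC(=O)OC)C(C(=O)OC)C(=O)OC | intermediate
4 | trimethyl methanetriacetate [dimethyl 3-(2-methoxy-2-oxoethyl)pentanedioate] | COC(=O)CC(CC(=O)OC)CC(=O)OC | intermediate
5 | sodium enolate of dimethyl 3-(1-methoxy-1,3-dioxopropan-2-yl)pentanedioate | [Na+].[O-]C=C(C(=O)OC)C(CC(=O)OC)CC(=O)OC | intermediate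
6 | dimethyl 3-[(1E)-1,3-dimethoxy-3-oxoprop-1-en-2-yl]pentanedioate | COC(=O)CC(CC(=O)OC)/C(C(=O)OC)=C\OC | intermediate
7 | 3-[(1E)-1,3-dimethoxy-3-oxoprop-1-en-2-yl]pentanedioic acid | OC(=O)CC(CC(=O)O)/C(C(=O)OC)=C\OC | intermediate
8 | methyl (2E)-2-(2,6-dioxooxan-4-yl)-3-methoxyprop-2-enoate | O=C1CC(CC(=O)O1)/C(C(=O)OC)=C\OC | intermediate
9 | 2-[3,4-bis(benzyloxy)phenyl]ethanol | OCCc1ccc(OCc2ccccc2)c(OCc2ccccc2)c1 | starting material
10 | (3R)-5-{2-[3,4-bis(benzyloxy)phenyl]ethoxy}-3-[(1E)-1,3-dimethoxy-3-oxoprop-1-en-2-yl]-5-oxopentanoic acid | OC(=O)C[C@H](CC(=O)OCCc1ccc(OCc2ccccc2)c(OCc2ccccc2)c1)/C(C(=O)OC)=C\OC | intermediate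
11 | (4S)-4-benzyl-1,3-thiazolidine-2-thione | S=C1N[C@@H](Cc2ccccc2)CS1 | starting material
12 | 2-[3,4-bis(benzyloxy)phenyl]ethyl (3R)-5-[(4S)-4-benzyl-2-sulfanylidene-1,3-thiazolidin-3-yl]-3-[(1E)-1,3-dimethoxy-3-oxoprop-1-en-2-yl]-5-oxopentanoate | S=C1SC[C@H](Cc2ccccc2)N1C(=O)C[C@H](CC(=O)OCCc1ccc(OCc2ccccc2)c(OCc2ccccc2)c1)/C(C(=O)OC)=C\OC | intermediate
13 | acetaldehyde | CC=O | starting material
14 | trichlorotitanium (2S,3R)-syn-aldolate formed from 12 plus acetaldehyde | S=C1SC[C@H](Cc2ccccc2)N1C(=O)[C@H]([C@@H](C)O[Ti](Cl)(Cl)Cl)[C@H](CC(=O)OCCc1ccc(OCc2ccccc2)c(OCc2ccccc2)c1)/C(C(=O)OC)=C\OC | intermediate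
15 | methyl (2R,3S,4S)-3-{[(4S)-4-benzyl-2-sulfanylidene-1,3-thiazolidin-3-yl]carbonyl}-4-(2-{2-[3,4-bis(benzyloxy)phenyl]ethoxy}-2-oxoethyl)-2-methyl-3,4-dihydro-2H-pyran-5-carboxylate | COC(=O)C1=CO[C@H](C)[C@@H](C(=O)N2C(=S)SC[C@@H]2Cc2ccccc2)[C@@H]1CC(=O)OCCc1ccc(OCc2ccccc2)c(OCc2ccccc2)c1 | intermediate
16 | methyl (2R,3R,4S)-4-(2-{2-[3,4-bis(benzyloxy)phenyl]ethoxy}-2-oxoethyl)-3-(hydroxymethyl)-2-methyl-3,4-dihydro-2H-pyran-5-carboxylate | COC(=O)C1=CO[C@H](C)[C@@H](CO)[C@@H]1CC(=O)OCCc1ccc(OCc2ccccc2)c(OCc2ccccc2)c1 | intermediate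
17 | methyl (2R,3R,4S)-4-{2-[2-(3,4-dihydroxyphenyl)ethoxy]-2-oxoethyl}-3-(hydroxymethyl)-2-methyl-3,4-dihydro-2H-pyran-5-carboxylate (CNP0204147.1) | COC(=O)C1=CO[C@H](C)[C@@H](CO)[C@@H]1CC(=O)OCCc1ccc(O)c(O)c1 | target

**Totals**

Total step count: 10. Longest linear sequence: 10 steps (1 → 17); compounds 2, 9, 11 and 13 enter as purchased materials.

**Steps most likely to fail, with fallbacks**

Step 8 (key step). The titanium alkoxide may not add to the methoxyacrylate in the same flask before retro-aldol or β-elimination sets in on warming. Lactonisation onto the saturated ester may compete, and the second equivalent of TiCl4 may start to cleave the aryl benzyl ethers. Fallback, setting out from 12: the aldol is run as in step 8 with one equivalent of TiCl4 and quenched at −78 °C, which should give the isolable syn β-hydroxy imide F1. Compound F1 is then closed in a separate Brønsted-acid-catalysed alkoxy exchange (pyridinium p-toluenesulfonate, toluene, 60 °C, 4 Å molecular sieves to take up methanol). Under these conditions transesterification of the saturated ester is not expected. The route is rejoined at 15.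

Step 6. Discrimination between the enantiotopic carbonyls may be weak or of the wrong sense with this bulky primary alcohol and the sp2-branched 3-substituent, and uncatalysed background opening may erode the selectivity. Fallback, setting out from 8: the anhydride is opened with 9 without chiral catalyst (Et3N, DMAP, CH2Cl2) to give the racemic hemiester F2. F2 is acylated onto 11 exactly as in step 7, which gives 12 together with its (3S)-diastereomer F3. The auxiliary then serves as a covalent resolving group: the two imides are separated by chromatography or crystallisation, and the route is rejoined at 12.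

Step 3. Formylation of three equivalent arms may over- and under-run (bis-formylation, recovered 4), and C-methylation may compete with O-methylation. Fallback, setting out from 1, with the arm fixed by construction:
- Michael addition of tert-butyl methyl malonate to 1 (NaOMe cat., MeOH) should give the mixed malonate, tert-butyl methyl 2-(1,5-dimethoxy-1,5-dioxopentan-3-yl)malonate F4.
- Trifluoroacetic acid in CH2Cl2 removes the tert-butyl group to give the malonic half-acid F5.
- BH3·SMe2 (THF, 0 °C) reduces only the acid to the β-hydroxy ester F6.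
- Dess–Martin periodinane gives the formyl ester, held as its enol, F7.
- Me2SO4/K2CO3 in acetone methylates the enol oxygen, and the route is rejoined at 6.

**Further compounds**

F1 | step 8 | 2-[3,4-bis(benzyloxy)phenyl]ethyl (3S,4S,5R)-4-{[(4S)-4-benzyl-2-sulfanylidene-1,3-thiazolidin-3-yl]carbonyl}-3-[(1E)-1,3-dimethoxy-3-oxoprop-1-en-2-yl]-5-hydroxyhexanoate (syn β-hydroxy imide) | S=C1SC[C@H](Cc2ccccc2)N1C(=O)[C@H]([C@@H](C)O)[C@H](CC(=O)OCCc1ccc(OCc2ccccc2)c(OCc2ccccc2)c1)/C(C(=O)OC)=C\OC
F2 | step 6 | racemic 5-{2-[3,4-bis(benzyloxy)phenyl]ethoxy}-3-[(1E)-1,3-dimethoxy-3-oxoprop-1-en-2-yl]-5-oxopentanoic acid | OC(=O)CC(CC(=O)OCCc1ccc(OCc2ccccc2)c(OCc2ccccc2)c1)/C(C(=O)OC)=C\OC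
F3 | step 6 | 2-[3,4-bis(benzyloxy)phenyl]ethyl (3S)-5-[(4S)-4-benzyl-2-sulfanylidene-1,3-thiazolidin-3-yl]-3-[(1E)-1,3-dimethoxy-3-oxoprop-1-en-2-yl]-5-oxopentanoate | S=C1SC[C@H](Cc2ccccc2)N1C(=O)C[C@@H](CC(=O)OCCc1ccc(OCc2ccccc2)c(OCc2ccccc2)c1)/C(C(=O)OC)=C\OC
F4 | step 3 | tert-butyl methyl 2-(1,5-dimethoxy-1,5-dioxopentan-3-yl)malonate | COC(=O)CC(CC(=O)OC)C(C(=O)OC)C(=O)OC(C)(C)C
F5 | step 3 | 2-(methoxycarbonyl)-3-(2-methoxy-2-oxoethyl)-5-methoxy-5-oxopentanoic acid (malonic half-acid) | COC(=O)CC(CC(=O)OC)C(C(=O)OC)C(=O)O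
F6 | step 3 | dimethyl 3-(3-hydroxy-1-methoxy-1-oxopropan-2-yl)pentanedioate | COC(=O)CC(CC(=O)OC)C(CO)C(=O)OC
F7 | step 3 | dimethyl 3-(3-hydroxy-1-methoxy-1-oxoprop-2-en-2-yl)pentanedioate (enol of the formyl ester) | COC(=O)CC(CC(=O)OC)C(=CO)C(=O)OC
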